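**Strategy**

The route rests on disconnecting C2–C3 of the tetrahydrofuran ring (O1, C2, C3, C4, C5; chain numbered C1 arylmethyl to C7 ketone). Both carbons are electrophilic by nature, C3 as an aldehyde and C2 as the O1-bearing carbon of a styryl enol ether. A triazolylidene carbene inverts the polarity of C3 and, in one operation, forges C2–C3, closes the furan-3-one ring and delivers the C1 methylene. The precursor is an open-chain (3R)-butanal carrying the (Z)-styryl ether on the C5 oxygen, with C7 masked as a 1,3-dithiane and both phenols benzylated. C5 is the sole stereocentre carried into this step; C2 and C3 are derived from it afterwards.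

Key step: step 10

Remark: the 2,5-cis tetrahydrofuran-3-one is assumed to be the more stable C2 epimer, as is usual for 2,5-disubstituted tetrahydrofuran-3-ones; a triisopropylsilyl ether and two commercial building blocks (O-benzylvanillin and a chiral-pool chlorohydrin ester) are chosen so that the approach to the precursor needs neither a resolution nor a migration-prone silyl group.

**Route**

Step 1
Reactants: 1 4-(benzyloxy)-3-methoxybenzaldehyde
Product: 2 2-[4-(benzyloxy)-3-methoxyphenyl]-1,3-dithiane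
Conditions: HS(CH2)3SH, BF3·OEt2 (cat.), CH2Cl2, 0 °C → rt
Reagents that add atoms: propane-1,3-dithiol, SCCCS
Why: Lewis acid-catalysed dithioacetalisation of an aryl aldehyde is fast at catalytic BF3 loading, leaves the aryl benzyl ether alone and installs the C7 acyl anion equivalent.

Step 2
Reactants: 1 4-(benzyloxy)-3-methoxybenzaldehyde
Product: 3 1-(benzyloxy)-4-ethynyl-2-methoxybenzene
Conditions: dimethyl (1-diazo-2-oxopropyl)phosphonate, K2CO3, MeOH, rt
Reagents that add atoms: dimethyl (1-diazo-2-oxopropyl)phosphonate, COP(=O)(OC)C(=[N+]=[N-])C(C)=O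
Why: The Seyferth–Gilbert homologation in its Ohira–Bestmann form converts an aryl aldehyde into the terminal alkyne in one step under mild carbonate base.

Step 3
Reactants: 4 ethyl (3R)-4-chloro-3-hydroxybutanoate
Product: 5 (3R)-4-chlorobutane-1,3-diol
Conditions: NaBH4, EtOH, 0 °C → rt
Reagents that add atoms: none
Why: Hydroxyl-assisted borohydride reduction of a β-hydroxy ester gives the 1,3-diol without touching the carbinol stereocentre, which is taken from the chiral pool and later becomes C5.

Step 4
Reactants: 5 (3R)-4-chlorobutane-1,3-diol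
Product: 6 (2R)-1-chloro-4-[(triisopropylsilyl)oxy]butan-2-ol
Conditions: i-Pr3SiCl, imidazole, CH2Cl2, 0 °C
Reagents that add atoms: chlorotriisopropylsilane, CC(C)[Si](Cl)(C(C)C)C(C)C
Why: Silyl ether formation is strongly selective for the primary hydroxyl on steric grounds, and the bulky triisopropylsilyl group is chosen because it resists oxygen-to-oxygen migration and hydroxide in step 7.

Step 5
Reactants: 6 (2R)-1-chloro-4-[(triisopropylsilyl)oxy]butan-2-ol
Product: 7 triisopropyl{2-[(2R)-oxiran-2-yl]ethoxy}silane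
Conditions: K2CO3, MeOH, rt
Reagents that add atoms: none
Why: Intramolecular Williamson closure of the chlorohydrin (3-exo-tet) displaces the primary chloride, so the configuration of the carbinol carbon is retained.

Step 6
Reactants: 2 2-[4-(benzyloxy)-3-methoxyphenyl]-1,3-dithiane, 7 triisopropyl{2-[(2R)-oxiran-2-yl]ethoxy}silane
Product: 9 (2R)-1-{2-[4-(benzyloxy)-3-methoxyphenyl]-1,3-dithian-2-yl}-4-[(triisopropylsilyl)oxy]butan-2-ol, via 2-aryl-2-lithio-1,3-dithiane 8 (not isolated)
Conditions: n-BuLi, THF, −30 °C; then 7, −30 °C → rt; aq. NH4Cl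
Reagents that add atoms: none
Why: In this Corey–Seebach umpolung the lithiated dithiane opens the terminal epoxide at its unsubstituted carbon (SN2), forming C6–C7 and leaving the C5 carbinol configuration untouched.

Step 7
Reactants: 9 (2R)-1-{2-[4-(benzyloxy)-3-methoxyphenyl]-1,3-dithian-2-yl}-4-[(triisopropylsilyl)oxy]butan-2-ol, 3 1-(benzyloxy)-4-ethynyl-2-methoxybenzene
Product: 10 {[(3R)-4-{2-[4-(benzyloxy)-3-methoxyphenyl]-1,3-dithian-2-yl}-3-{[(Z)-2-[4-(benzyloxy)-3-methoxyphenyl]ethenyl]oxy}butyl]oxy}triisopropylsilane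
Conditions: 3 (3 equiv), CsOH·H2O (20 mol%), NMP, 90 °C
Reagents that add atoms: none
Why: Base-catalysed anti-Markovnikov hydroalkoxylation of an arylacetylene proceeds by anti addition of the caesium alkoxide and protonation of the benzylic vinyl anion, which should give the (Z)-β-alkoxystyrene while dithiane, benzyl ethers and the hindered silyl ether tolerate the base.

Step 8
Reactants: 10 {[(3R)-4-{2-[4-(benzyloxy)-3-methoxyphenyl]-1,3-dithian-2-yl}-3-{[(Z)-2-[4-(benzyloxy)-3-methoxyphenyl]ethenyl]oxy}butyl]oxy}triisopropylsilane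
Product: 11 (3R)-4-{2-[4-(benzyloxy)-3-methoxyphenyl]-1,3-dithian-2-yl}-3-{[(Z)-2-[4-(benzyloxy)-3-methoxyphenyl]ethenyl]oxy}butan-1-ol
Conditions: Bu4NF, THF, 0 °C → rt
Reagents that add atoms: none
Why: Fluoride-induced desilylation frees the primary alcohol under conditions that are neutral to the enol ether, the dithiane and the benzyl ethers.

Step 9
Reactants: 11 (3R)-4-{2-[4-(benzyloxy)-3-methoxyphenyl]-1,3-dithian-2-yl}-3-{[(Z)-2-[4-(benzyloxy)-3-methoxyphenyl]ethenyl]oxy}butan-1-ol
Product: 12 (3R)-4-{2-[4-(benzyloxy)-3-methoxyphenyl]-1,3-dithian-2-yl}-3-{[(Z)-2-[4-(benzyloxy)-3-methoxyphenyl]ethenyl]oxy}butanal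
Conditions: SO3·pyridine, DMSO, i-Pr2NEt, CH2Cl2, 0 °C
Reagents that add atoms: none
Why: The Parikh–Doering oxidation stops at the aldehyde, does not oxidise thioacetal sulfur or the electron-rich enol ether, and its brief cold exposure to amine limits β-elimination.

Step 10
Reactants: 12 (3R)-4-{2-[4-(benzyloxy)-3-methoxyphenyl]-1,3-dithian-2-yl}-3-{[(Z)-2-[4-(benzyloxy)-3-methoxyphenyl]ethenyl]oxy}butanal
Product: 14 (2R,5R)-2-[4-(benzyloxy)-3-methoxybenzyl]-5-({2-[4-(benzyloxy)-3-methoxyphenyl]-1,3-dithian-2-yl}methyl)dihydrofuran-3(2H)-one, via 2,5-trans ketone epimer 13 (not isolated)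
Conditions: 2-mesityl-6,7-dihydro-5H-pyrrolo[2,1-c][1,2,4]triazol-2-ium chloride (20 mol%), DBU (15 mol%), 1,4-dioxane (0.02 M), 80 °C; then DBU (0.3 equiv), rt
Reagents that add atoms: none
Why: Proposed new method: the carbene adds to the C3 aldehyde and tautomerises to the enaminol (Breslow intermediate), whose nucleophilic C3 bonds to C2 of the enol ether while its hydroxyl proton passes to C1, either in one Conia-ene-like event or through the O1-stabilised oxocarbenium ion, and the resulting alkoxide expels the carbene to leave the C3 ketone. The closest known reaction type is the carbene-catalysed intramolecular hydroacylation of aryl vinyl ethers to benzofuran-3(2H)-ones (and of unactivated alkenes to chromanones); an enolisable aliphatic aldehyde on a flexible tether has not been used in it. The tetrahydrofuranone ring (O1, C2, C3, C4, C5) closes in the 5-exo-trig mode. C2 is the only new stereocentre and is not relied on kinetically: lying between O1 and the C3 carbonyl it epimerises under DBU, so the 2,5-trans epimer 13 should drain into the 2,5-cis ketone 14 under thermodynamic control by the fixed C5 centre. The step needs regioselectivity for C2 over C1, secured by the enol ether polarisation (C1 is the proton acceptor) and the five-membered closure, and chemoselectivity against crossed benzoin closure onto C7 and E1cB loss of the C5 oxygen, secured by the dithiane mask at C7, base kept below the azolium loading and high dilution.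

Step 11
Reactants: 14 (2R,5R)-2-[4-(benzyloxy)-3-methoxybenzyl]-5-({2-[4-(benzyloxy)-3-methoxyphenyl]-1,3-dithian-2-yl}methyl)dihydrofuran-3(2H)-one
Product: 15 (2R,3R,5R)-2-[4-(benzyloxy)-3-methoxybenzyl]-5-({2-[4-(benzyloxy)-3-methoxyphenyl]-1,3-dithian-2-yl}methyl)tetrahydrofuran-3-ol
Conditions: LiBH(s-Bu)3, THF, −78 °C; MeOH, aq. NH4Cl (no peroxide work-up)
Reagents that add atoms: none
Why: In this substrate-controlled ketone reduction the bulky hydride attacks C3 from the ring face opposite the cis C2 and C5 substituents, so the new hydroxyl should come out cis to both (3R).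

Step 12
Reactants: 15 (2R,3R,5R)-2-[4-(benzyloxy)-3-methoxybenzyl]-5-({2-[4-(benzyloxy)-3-methoxyphenyl]-1,3-dithian-2-yl}methyl)tetrahydrofuran-3-ol
Product: 16 1-[4-(benzyloxy)-3-methoxyphenyl]-2-{(2R,4R,5R)-5-[4-(benzyloxy)-3-methoxybenzyl]-4-hydroxytetrahydrofuran-2-yl}ethan-1-one
Conditions: I2, NaHCO3, acetone/H2O, 0 °C; aq. Na2S2O3
Reagents that add atoms: water, O
Why: Iodine-mediated oxidative hydrolysis of a 2-aryl-2-alkyl-1,3-dithiane unmasks the C7 aryl ketone under buffered conditions that spare the secondary alcohol, the benzyl ethers and the β-alkoxy ketone.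

Step 13
Reactants: 16 1-[4-(benzyloxy)-3-methoxyphenyl]-2-{(2R,4R,5R)-5-[4-(benzyloxy)-3-methoxybenzyl]-4-hydroxytetrahydrofuran-2-yl}ethan-1-one
Product: 17 renealtin A, 1-(4-hydroxy-3-methoxyphenyl)-2-[(2R,4R,5R)-4-hydroxy-5-(4-hydroxy-3-methoxybenzyl)tetrahydrofuran-2-yl]ethan-1-one
Conditions: H2 (1 atm), Pd/C (10 wt%), EtOAc/EtOH, rt
Reagents that add atoms: none
Why: Hydrogenolysis of the two aryl benzyl ethers over palladium on carbon is run only after the sulfur has been removed and should outpace reduction of the electron-rich aryl ketone, with no stereocentre involved.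

**Compound list**

1 | 4-(benzyloxy)-3-methoxybenzaldehyde (O-benzylvanillin) | COc1cc(C=O)ccc1OCc1ccccc1 | starting material
2 | 2-[4-(benzyloxy)-3-methoxyphenyl]-1,3-dithiane | COc1cc(C2SCCCS2)ccc1OCc1ccccc1 | intermediate
3 | 1-(benzyloxy)-4-ethynyl-2-methoxybenzene | COc1cc(C#C)ccc1OCc1ccccc1 | intermediate
4 | ethyl (3R)-4-chloro-3-hydroxybutanoate | CCOC(=O)C[C@@H](O)CCl | starting material
5 | (3R)-4-chlorobutane-1,3-diol | OCC[C@@H](O)CCl | intermediate
6 | (2R)-1-chloro-4-[(triisopropylsilyl)oxy]butan-2-ol | CC(C)[Si](OCC[C@@H](O)CCl)(C(C)C)C(C)C | intermediate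
7 | triisopropyl{2-[(2R)-oxiran-2-yl]ethoxy}silane | CC(C)[Si](OCC[C@@H]1CO1)(C(C)C)C(C)C | intermediate
8 | 2-[4-(benzyloxy)-3-methoxyphenyl]-2-lithio-1,3-dithiane | [Li]C1(SCCCS1)c1ccc(OCc2ccccc2)c(OC)c1 | intermediate
9 | (2R)-1-{2-[4-(benzyloxy)-3-methoxyphenyl]-1,3-dithian-2-yl}-4-[(triisopropylsilyl)oxy]butan-2-ol | COc1cc(C2(C[C@H](O)CCO[Si](C(C)C)(C(C)C)C(C)C)SCCCS2)ccc1OCc1ccccc1 | intermediate
10 | {[(3R)-4-{2-[4-(benzyloxy)-3-methoxyphenyl]-1,3-dithian-2-yl}-3-{[(Z)-2-[4-(benzyloxy)-3-methoxyphenyl]ethenyl]oxy}butyl]oxy}triisopropylsilane | CC(C)[Si](OCC[C@H](CC1(SCCCS1)c1ccc(OCc2ccccc2)c(OC)c1)O/C=C\c1ccc(OCc2ccccc2)c(OC)c1)(C(C)C)C(C)C | intermediate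
11 | (3R)-4-{2-[4-(benzyloxy)-3-methoxyphenyl]-1,3-dithian-2-yl}-3-{[(Z)-2-[4-(benzyloxy)-3-methoxyphenyl]ethenyl]oxy}butan-1-ol | OCC[C@H](CC1(SCCCS1)c1ccc(OCc2ccccc2)c(OC)c1)O/C=C\c1ccc(OCc2ccccc2)c(OC)c1 | intermediate
12 | (3R)-4-{2-[4-(benzyloxy)-3-methoxyphenyl]-1,3-dithian-2-yl}-3-{[(Z)-2-[4-(benzyloxy)-3-methoxyphenyl]ethenyl]oxy}butanal | O=CC[C@H](CC1(SCCCS1)c1ccc(OCc2ccccc2)c(OC)c1)O/C=C\c1ccc(OCc2ccccc2)c(OC)c1 | intermediate
13 | (2S,5R)-2-[4-(benzyloxy)-3-methoxybenzyl]-5-({2-[4-(benzyloxy)-3-methoxyphenyl]-1,3-dithian-2-yl}methyl)dihydrofuran-3(2H)-one (2,5-trans) | COc1cc(C[C@@H]2O[C@@H](CC3(SCCCS3)c3ccc(OCc4ccccc4)c(OC)c3)CC2=O)ccc1OCc1ccccc1 | intermediate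
14 | (2R,5R)-2-[4-(benzyloxy)-3-methoxybenzyl]-5-({2-[4-(benzyloxy)-3-methoxyphenyl]-1,3-dithian-2-yl}methyl)dihydrofuran-3(2H)-one (2,5-cis) | COc1cc(C[C@H]2O[C@@H](CC3(SCCCS3)c3ccc(OCc4ccccc4)c(OC)c3)CC2=O)ccc1OCc1ccccc1 | intermediate
15 | (2R,3R,5R)-2-[4-(benzyloxy)-3-methoxybenzyl]-5-({2-[4-(benzyloxy)-3-methoxyphenyl]-1,3-dithian-2-yl}methyl)tetrahydrofuran-3-ol | COc1cc(C[C@H]2O[C@@H](CC3(SCCCS3)c3ccc(OCc4ccccc4)c(OC)c3)C[C@H]2O)ccc1OCc1ccccc1 | intermediate
16 | 1-[4-(benzyloxy)-3-methoxyphenyl]-2-{(2R,4R,5R)-5-[4-(benzyloxy)-3-methoxybenzyl]-4-hydroxytetrahydrofuran-2-yl}ethan-1-one | COc1cc(C[C@H]2O[C@@H](CC(=O)c3ccc(OCc4ccccc4)c(OC)c3)C[C@H]2O)ccc1OCc1ccccc1 | intermediate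
17 | renealtin A, 1-(4-hydroxy-3-methoxyphenyl)-2-[(2R,4R,5R)-4-hydroxy-5-(4-hydroxy-3-methoxybenzyl)tetrahydrofuran-2-yl]ethan-1-one | COc1cc(C[C@H]2O[C@@H](CC(=O)c3ccc(O)c(OC)c3)C[C@H]2O)ccc1O | target

**Step count and risks**

Total step count: 13. Longest linear sequence: 11 steps (from 4 to 17 through steps 3 to 13).

Steps most likely to fail:

1. Step 10. The enolisable, β-oxygenated aldehyde may lose the styryloxy group from C5 by E1cB elimination before the carbene engages it, or may couple with itself in an acyloin reaction. The enaminol may also fail to hand its proton to the electron-rich alkene, and the C2 equilibration may stop short of the cis epimer or open the ring by retro-oxa-Michael reaction. The fallback uses known chemistry, sets out from 12 and returns at 14: a thiol-catalysed radical-chain hydroacylation (methyl thioglycolate 0.3 equiv, AIBN added in portions, chlorobenzene, 80 °C). The thiyl radical abstracts the formyl hydrogen, the acyl radical at C3 closes 5-exo-trig onto C2 to give the benzylic C1 radical, and this takes hydrogen back from the thiol. Brief treatment with DBU at rt then equilibrates C2 to 14. This fallback makes no compound outside the list (F0).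

2. Step 7. Addition of a hindered secondary alkoxide to an electron-rich arylacetylene may be slow, and the hot basic medium may cause silyl migration to the secondary oxygen or erosion of the alkene geometry. The fallback sets out from 1 and 9 and returns at 10. Stork–Zhao olefination of 1 with (iodomethyl)triphenylphosphonium iodide and NaN(SiMe3)2 (THF, −78 °C) should give (Z)-1-(benzyloxy)-4-(2-iodoethenyl)-2-methoxybenzene F1. An Ullmann-type C–O coupling of 9 with F1 (CuI, 3,4,7,8-tetramethyl-1,10-phenanthroline, Cs2CO3, toluene, 80 °C) then forms the enol ether with retention of alkene geometry and under much milder base.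

3. Step 13. Over-reduction of the aryl ketone (to the benzylic alcohol or methylene) and poisoning of the palladium surface by sulfur residues carried over from step 12 may spoil the last step. The fallback sets out from 15 and returns at 17. The benzyl ethers are removed while C7 is still masked, with BCl3 and pentamethylbenzene in CH2Cl2 at −78 °C, giving (2R,3R,5R)-2-(4-hydroxy-3-methoxybenzyl)-5-{[2-(4-hydroxy-3-methoxyphenyl)-1,3-dithian-2-yl]methyl}tetrahydrofuran-3-ol F2. Alkylative dithiane hydrolysis (MeI, CaCO3, MeCN/H2O, 40 °C) then releases the ketone and gives 17 directly, so that the aryl ketone never meets hydrogen and a metal surface never meets sulfur.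

**Further compounds**

F0 | step 10 | none | none
F1 | step 7 | (Z)-1-(benzyloxy)-4-(2-iodoethenyl)-2-methoxybenzene | COc1cc(/C=C\I)ccc1OCc1ccccc1
F2 | step 13 | (2R,3R,5R)-2-(4-hydroxy-3-methoxybenzyl)-5-{[2-(4-hydroxy-3-methoxyphenyl)-1,3-dithian-2-yl]methyl}tetrahydrofuran-3-ol | COc1cc(C[C@H]2O[C@@H](CC3(SCCCS3)c3ccc(O)c(OC)c3)C[C@H]2O)ccc1O
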